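**Plan**

1. Labels: flavone numbering (ring A C5–C8; pyranone ring C with O1, C2, C3, C4; ring B C1'–C6'); ring D is the dimethylpyran on C7–O/C8; ring E is the oxepine; Ca is the carbon on C3 and Cb the oxygen-bearing carbon of ring E.
2. Retrosynthesis: first the two C–CH3 bonds of the carbinol (ester plus MeMgBr), then Ca–Cb and C2–C1' together, which splits the target into a 3-formyl pyranochromone (rings A, C, D) and a bromoaryloxy phosphonoacetate (ring B, ether O, Cb).
3. Enabling feature: on ring C the C3 formyl carbon and the acidic C2–H of the γ-pyranone are a 1,3 pair of reactive sites; on ring B the phosphonate carbon and C1'–Br are a 1,4 pair across the ether oxygen; olefination plus C–H arylation is therefore a (4+3) annulation that closes ring E.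
4. Forward order: ring C (Vilsmeier–Haack), ring D (propargyl ether Claisen cascade), ring E (key step), then hydrogenation, carbinol formation and deprotection.
5. Stereochemistry: the only stereocentre (Cb, R) is set after the annulation by carboxylate-directed asymmetric hydrogenation of the ring-locked Z enol ether acid. The helpers leave as follows: phosphonate and bromide in the key step, the Ca=Cb unsaturation in the hydrogenation, the ester as the carbinol.

Key step: step 8

**Route**

Step 1
Reactants: 1 2,4,6-trihydroxyacetophenone
Product: 2 5,7-dihydroxy-4-oxo-4H-chromene-3-carbaldehyde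
Conditions: POCl3 (4 equiv), DMF, 0 to 50 °C; then ice water
Reagents that add atoms: N,N-dimethylformamide, CN(C)C=O; water, O
Why: Vilsmeier–Haack double formylation of the acetyl methyl group and closure of one of the two equivalent ortho hydroxyls onto the iminium carbon should build ring C with its C3 formyl group in one step, the phenols being masked in the flask as formates or phosphorodichloridates that hydrolyse on work-up.

Step 2
Reactants: 2 5,7-dihydroxy-4-oxo-4H-chromene-3-carbaldehyde; 3 3-chloro-3-methylbut-1-yne
Product: 4 5-hydroxy-7-[(2-methylbut-3-yn-2-yl)oxy]-4-oxo-4H-chromene-3-carbaldehyde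
Conditions: K2CO3 (1.5 equiv), KI (0.2 equiv), CuI (5 mol %), MeCN, 60 °C
Reagents that add atoms: none
Why: CuI-assisted Williamson-type O-alkylation of the free C7 phenol by the tertiary propargylic chloride should be selective because the C5 hydroxyl is held in a hydrogen bond to the C4 carbonyl and is unreactive.

Step 3
Reactants: 4 5-hydroxy-7-[(2-methylbut-3-yn-2-yl)oxy]-4-oxo-4H-chromene-3-carbaldehyde
Product: 6 5-hydroxy-8,8-dimethyl-4-oxo-4H,8H-pyrano[2,3-f]chromene-3-carbaldehyde, via C8 allenyl phenol 5 (not isolated)
Conditions: o-xylene, 140 °C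
Reagents that add atoms: none
Why: Aromatic propargyl Claisen rearrangement to C8 gives allenyl phenol 5, which closes ring D by 1,5-hydrogen shift and oxa-6π electrocyclisation, and with the C5 hydroxyl free and chelated the migration is expected to go to C8 (angular fusion) as in related chelated hydroxy chromones, xanthones and acridones.

Step 4
Reactants: 7 resorcinol
Product: 8 3-(methoxymethoxy)phenol
Conditions: MOMCl (1.0 equiv), K2CO3 (1.2 equiv), acetone, 0 to 23 °C
Reagents that add atoms: chloromethyl methyl ether, COCCl
Why: Williamson-type mono-alkylation of the symmetrical diphenol with one equivalent of the chloromethyl ether should give the mono ether, which is separated from the diether and unchanged resorcinol by extraction and chromatography.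

Step 5
Reactants: 8 3-(methoxymethoxy)phenol
Product: 9 2-bromo-5-(methoxymethoxy)phenol
Conditions: NBS (1.0 equiv), iPr2NH (10 mol %), CH2Cl2, 0 °C
Reagents that add atoms: N-bromosuccinimide, O=C1CCC(=O)N1Br
Why: Amine-mediated ortho-selective electrophilic aromatic bromination of the phenol, in which the hydrogen-bonded N-bromoamine should deliver bromine to the ortho position that is also para to the acetal oxygen and not to the hindered position between the two oxygens.

Step 6
Reactants: 10 trimethyl phosphonoacetate
Product: 11 methyl 2-diazo-2-(dimethoxyphosphoryl)acetate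
Conditions: 4-acetamidobenzenesulfonyl azide (1.1 equiv), DBU (1.2 equiv), MeCN, 0 to 23 °C
Reagents that add atoms: 4-acetamidobenzenesulfonyl azide, CC(=O)Nc1ccc(cc1)S(=O)(=O)N=[N+]=[N-]
Why: Regitz diazo transfer to the doubly activated methylene group of the phosphonoacetate.

Step 7
Reactants: 9 2-bromo-5-(methoxymethoxy)phenol; 11 methyl 2-diazo-2-(dimethoxyphosphoryl)acetate
Product: 12 methyl 2-[2-bromo-5-(methoxymethoxy)phenoxy]-2-(dimethoxyphosphoryl)acetate
Conditions: Rh2(OAc)4 (1 mol %), toluene, 80 °C, slow addition of 11
Reagents that add atoms: none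
Why: Rhodium carbenoid O–H insertion into the phenol forms the O–Cb aryl ether bond and gives the aryloxy phosphonoacetate directly, a standard entry to Horner–Wadsworth–Emmons reagents of this kind.

Step 8
Reactants: 6 5-hydroxy-8,8-dimethyl-4-oxo-4H,8H-pyrano[2,3-f]chromene-3-carbaldehyde; 12 methyl 2-[2-bromo-5-(methoxymethoxy)phenoxy]-2-(dimethoxyphosphoryl)acetate
Product: 14 ring E dehydro ester (5-hydroxy-4'-(methoxymethoxy)flavone with ring D fused at C7–O/C8 and the oxepine ring E C3–CaH=Cb(CO2Me)–O–C2'), via Z enol ether acrylate 13 (not isolated)
Conditions: Cs2CO3 (3.5 equiv), Pd(OAc)2 (10 mol %), PCy3·HBF4 (20 mol %), PivOH (30 mol %), DMA, Ar, 23 °C for 2 h, then 110 °C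
Reagents that add atoms: none
Why: Caesium carbonate deprotonates phosphonate 12 and Horner–Wadsworth–Emmons olefination of the C3 formyl group of 6 forms the Ca=Cb bond as the Z enol ether acrylate 13 (chromonyl cis to the aryloxy group, trans to the ester); on heating, zerovalent palladium inserts into the C1'–Br bond, and pivalate-assisted concerted metalation–deprotonation of the acidic C2–H of the γ-pyranone followed by reductive elimination forms the C2–C1' bond. The closest known reaction types are the olefination of 3-formylchromones with α-aryloxy phosphonoacetates and the intramolecular direct arylation of a chromone C2–H bond by a tethered aryl bromide under Pd(OAc)2 and a trialkylphosphine, run here in one flask with one base. Ring E is closed in the arylation event through an eight-membered palladacycle whose reductive elimination gives the seven-membered ring, formally a 7-endo attack on the C2=C3 bond, so that the two events together are a (4+3) annulation of the C2/C3/Ca unit of ring C with the C1'/C2'/O/Cb unit of ring B. No stereocentre is formed, because Cb stays trigonal until step 10. The step needs Z geometry at Ca=Cb, which the thermodynamically controlled olefination favours and which the cyclisation drains, since the E isomer cannot reach C2 and can equilibrate by reversible conjugate addition of pivalate at C2; it also needs arylation at C2–H and not at the Ca=Cb or ring D double bonds, which is secured because C2–H is the only C–H bond within reach of the arylpalladium and a Heck closure onto Ca would be a disfavoured 5-endo process.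

Step 9
Reactants: 14 ring E dehydro ester
Product: 15 ring E dehydro acid (as 14 with CO2H on Cb)
Conditions: LiOH·H2O (3 equiv), THF/H2O (3:1), 23 °C; then 1 M HCl to pH 3 at 0 °C
Reagents that add atoms: lithium hydroxide, [Li+].[OH-]
Why: Saponification of the methyl ester frees the carboxyl group that directs the hydrogenation, the 2-aryl pyranone and the acetal being expected to tolerate cold aqueous hydroxide and brief acidification.

Step 10
Reactants: 15 ring E dehydro acid
Product: 16 (R)-dihydro acid (ring E C3–CaH2–CbH(CO2H)–O–C2', Cb R)
Conditions: Ru(OAc)2(BINAP) (2 mol %; ligand antipode chosen for the Cb configuration, see Why), H2 (30 atm), MeOH, 30 °C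
Reagents that add atoms: none
Why: Carboxylate-directed asymmetric hydrogenation of a Z-configured α-aryloxy acrylic acid, a substrate class that catalysts of the type Ru(OAc)2(BINAP) reduce enantioselectively, should set the R configuration at Cb by delivery of hydrogen to one face of the ring-locked Ca=Cb bond, the ligand antipode being the one that a first run shows to give the R acid, while the ring D double bond and the tetrasubstituted C2=C3 bond lack a directing group and should stay untouched.

Step 11
Reactants: 16 (R)-dihydro acid
Product: 17 (R)-dihydro methyl ester (as 16 with CO2Me on Cb)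
Conditions: TMSCHN2 (1.2 equiv), toluene/MeOH (4:1), 0 °C
Reagents that add atoms: (trimethylsilyl)diazomethane, C[Si](C)(C)C=[N+]=[N-]
Why: Diazoalkane esterification of the carboxylic acid under neutral conditions should leave the α stereocentre and the chelated C5 phenol untouched.

Step 12
Reactants: 17 (R)-dihydro methyl ester
Product: 18 4'-O-methoxymethyl ether of the target (Cb carries C(CH3)2OH, Cb R)
Conditions: MeMgBr (6 equiv), THF, −40 to 0 °C; then aq NH4Cl
Reagents that add atoms: methylmagnesium bromide, C[Mg]Br
Why: Double Grignard addition to the ester builds the dimethyl carbinol, the first equivalent turning the C5 phenol into a magnesium chelate with the C4 carbonyl that shields the vinylogous ester carbonyl of ring C, and addition to the ester being faster than its enolisation so that Cb should keep its configuration.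

Step 13
Reactants: 18 4'-O-methoxymethyl ether of the target
Product: 19 target CNP0329736.1 (5,4'-dihydroxyflavone with ring D and ring E C3–CH2–CH[C(CH3)2OH]–O–C2', Cb R)
Conditions: 3 M aq HCl, MeOH, 45 °C
Reagents that add atoms: none
Why: Acid-catalysed acetal exchange removes the methoxymethyl group from the C4' phenol under conditions that the 2,2-dimethylchromene, the aryl alkyl ether of ring E and the tertiary alcohol, whose ionisation is disfavoured by the neighbouring oxygen-bearing carbon, are expected to tolerate.

**Compound list**

1 | 2,4,6-trihydroxyacetophenone | CC(=O)c1c(O)cc(O)cc1O | starting material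
2 | 5,7-dihydroxy-4-oxo-4H-chromene-3-carbaldehyde | O=Cc1coc2cc(O)cc(O)c2c1=O | intermediate
3 | 3-chloro-3-methylbut-1-yne | CC(C)(Cl)C#C | starting material
4 | 5-hydroxy-7-[(2-methylbut-3-yn-2-yl)oxy]-4-oxo-4H-chromene-3-carbaldehyde | O=Cc1coc2cc(OC(C)(C)C#C)cc(O)c2c1=O | intermediate
5 | 5,7-dihydroxy-8-(3-methylbuta-1,2-dien-1-yl)-4-oxo-4H-chromene-3-carbaldehyde (C8 allenyl phenol) | O=Cc1coc2c(C=C=C(C)C)c(O)cc(O)c2c1=O | intermediate
6 | 5-hydroxy-8,8-dimethyl-4-oxo-4H,8H-pyrano[2,3-f]chromene-3-carbaldehyde | CC1(C)C=Cc2c(cc(O)c3c(=O)c(C=O)coc23)O1 | intermediate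
7 | resorcinol | Oc1cccc(O)c1 | starting material
8 | 3-(methoxymethoxy)phenol | COCOc1cccc(O)c1 | intermediate
9 | 2-bromo-5-(methoxymethoxy)phenol | COCOc1ccc(Br)c(O)c1 | intermediate
10 | trimethyl phosphonoacetate | COC(=O)CP(=O)(OC)OC | starting material
11 | methyl 2-diazo-2-(dimethoxyphosphoryl)acetate | COC(=O)C(=[N+]=[N-])P(=O)(OC)OC | intermediate
12 | methyl 2-[2-bromo-5-(methoxymethoxy)phenoxy]-2-(dimethoxyphosphoryl)acetate | COCOc1ccc(Br)c(OC(C(=O)OC)P(=O)(OC)OC)c1 | intermediate
13 | methyl (Z)-2-[2-bromo-5-(methoxymethoxy)phenoxy]-3-(5-hydroxy-8,8-dimethyl-4-oxo-4H,8H-pyrano[2,3-f]chromen-3-yl)prop-2-enoate (Z enol ether acrylate) | COC(=O)/C(Oc1cc(OCOC)ccc1Br)=C/c1coc2c3C=CC(C)(C)Oc3cc(O)c2c1=O | intermediate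
14 | ring E dehydro ester: 5-hydroxy-4'-(methoxymethoxy)flavone with ring D at C7–O/C8 and ring E C3–CaH=Cb(CO2Me)–O–C2' | CC1(C)C=Cc2c(cc(O)c3c(=O)c4c(oc23)-c2ccc(OCOC)cc2OC(C(=O)OC)=C4)O1 | intermediate
15 | ring E dehydro acid: as 14 with CO2H on Cb | CC1(C)C=Cc2c(cc(O)c3c(=O)c4c(oc23)-c2ccc(OCOC)cc2OC(C(=O)O)=C4)O1 | intermediate
16 | (R)-dihydro acid: ring E C3–CaH2–CbH(CO2H)–O–C2', Cb R | CC1(C)C=Cc2c(cc(O)c3c(=O)c4c(oc23)-c2ccc(OCOC)cc2O[C@@H](C(=O)O)C4)O1 | intermediate
17 | (R)-dihydro methyl ester: as 16 with CO2Me on Cb | CC1(C)C=Cc2c(cc(O)c3c(=O)c4c(oc23)-c2ccc(OCOC)cc2O[C@@H](C(=O)OC)C4)O1 | intermediate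
18 | 4'-O-methoxymethyl ether of the target: Cb carries C(CH3)2OH, Cb R | CC1(C)C=Cc2c(cc(O)c3c(=O)c4c(oc23)-c2ccc(OCOC)cc2O[C@@H](C(C)(C)O)C4)O1 | intermediate
19 | CNP0329736.1: 5,4'-dihydroxyflavone with ring D at C7–O/C8 and ring E C3–CH2–CH[C(CH3)2OH]–O–C2', Cb R | CC1(C)C=Cc2c(cc(O)c3c(=O)c4c(oc23)-c2ccc(O)cc2O[C@@H](C(C)(C)O)C4)O1 | target

**Step count and risks**

Total steps: 13. Longest linear sequence: 9 steps (1, 2, 3, 8, 9, 10, 11, 12, 13; the branch 4, 5, 7, 8 to 13 is equally long).

Step 8. What may go wrong: olefination giving much of the E isomer that cannot close; slow closure of the seven-membered ring with competing loss of bromine from the arylpalladium; base-induced opening of the pyranone of 6 before olefination. The fallback sets out from 8, 11 and 6 and comes back at 14. Rh2(OAc)4-catalysed O–H insertion of 11 into 8 would give methyl 2-(dimethoxyphosphoryl)-2-[3-(methoxymethoxy)phenoxy]acetate F1. Olefination of 6 with F1 (LiCl, DBU, MeCN, 23 °C) would give the bromine-free Z enol ether acrylate F2, which is isolated and freed of any E isomer. Ring E would then be closed by a twofold C–H coupling with divalent palladium (Pd(OAc)2, AgOAc, PivOH, 110 °C) between C2–H of ring C and the ring B C–H that is ortho to the ether oxygen and para to the acetal oxygen, a known dehydrogenative C2 arylation of chromones, giving 14.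

Step 10. What may go wrong: poor facial discrimination on the ring-locked enol ether, inhibition of the catalyst by the chelating C5 hydroxyl/C4 carbonyl pair, or slow turnover. The fallback sets out from 15 and comes back at 16. Hydrogenation with the racemic catalyst Ru(OAc)2(rac-BINAP) would give the racemic dihydro acid F3. Classical resolution by crystallisation of the 1-phenylethylammonium salt of the R acid F4 (with the amine enantiomer that makes this salt the less soluble one) and acidification would give 16. The S acid can be recycled by esterification, base epimerisation and saponification.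

Step 12. What may go wrong: competing 1,2-addition to the C4 carbonyl of ring C, or enolisation of the ester with loss of configuration at Cb. The fallback sets out from 16 (step 11 is skipped) and comes back at 18. MeLi (4 equiv, THF, −78 to 0 °C) would add once to the lithium carboxylate and give, after aqueous work-up, the (R)-methyl ketone F5, the dilithium gem-diolate blocking a second addition. MeTi(OiPr)3 (THF, −20 to 23 °C), a non-basic reagent that adds to ketones but not to vinylogous esters, would then give 18.

**Further compounds**

F1 | step 8 | methyl 2-(dimethoxyphosphoryl)-2-[3-(methoxymethoxy)phenoxy]acetate | COCOc1cccc(OC(C(=O)OC)P(=O)(OC)OC)c1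
F2 | step 8 | methyl (Z)-3-(5-hydroxy-8,8-dimethyl-4-oxo-4H,8H-pyrano[2,3-f]chromen-3-yl)-2-[3-(methoxymethoxy)phenoxy]prop-2-enoate | COC(=O)/C(Oc1cccc(OCOC)c1)=C/c1coc2c3C=CC(C)(C)Oc3cc(O)c2c1=O
F3 | step 10 | racemic dihydro acid (16 and its enantiomer) | CC1(C)C=Cc2c(cc(O)c3c(=O)c4c(oc23)-c2ccc(OCOC)cc2OC(C(=O)O)C4)O1
F4 | step 10 | 1-phenylethylammonium salt of the (R)-dihydro acid (hand of the amine not drawn) | CC1(C)C=Cc2c(cc(O)c3c(=O)c4c(oc23)-c2ccc(OCOC)cc2O[C@@H](C([O-])=O)C4)O1.CC([NH3+])c1ccccc1
F5 | step 12 | (R)-methyl ketone (as 16 with C(=O)CH3 on Cb) | CC1(C)C=Cc2c(cc(O)c3c(=O)c4c(oc23)-c2ccc(OCOC)cc2O[C@@H](C(C)=O)C4)O1
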